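**Retrosynthetic overview**

1. Ring C (the pyranone) is the only ring that has to be made. It is closed first, on the bought ring A ketone: acetophenone 1 → enaminone 2 → chromone 3.
2. Key disconnection C2–C1′: the partners are chromone 3 and the bought ring B aryl iodide 4. Chromone 3 is zincated at C2 to give 5, a β-metalated enone that acts as a homoenolate-type d3 carbanion at the carbon that is normally the Michael-acceptor terminus. Negishi coupling of 5 with the electrophilic aryl carbon of 4 gives flavone aldehyde 6.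
3. 5′-OH ⇐ 5′-CHO: Baeyer–Villiger/Dakin oxidation (6 → formate 7 → phenol 8). This is why cheap 5-iodoveratraldehyde can carry the whole ring B pattern, with its aldehyde left unprotected through the coupling.
4. 5-OH ⇐ 5-OMe: chelation-controlled BCl3 demethylation as the last step (8 → boron chelate 9 → target 10).

Assumption: the target has no stereocentre and no stereogenic axis, so it is achiral and no stereocontrol is needed; 1 and 4 are taken as catalogue chemicals.

**Route**

Step 1
Reactants: 1 1-(2-hydroxy-4,5,6-trimethoxyphenyl)ethan-1-one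
Product: 3 5,6,7-trimethoxy-4H-chromen-4-one, via enaminone 2 (not isolated)
Conditions: Me2NCH(OMe)2 (3 equiv), toluene, 110 °C, 4 h; evaporate; then conc. HCl (2 equiv), CH2Cl2, 40 °C, 1 h
Reagents that add atoms: N,N-dimethylformamide dimethyl acetal, COC(OC)N(C)C
Why: Condensation of the methyl ketone with the amide acetal gives the enaminone, and acid-promoted intramolecular oxa-Michael addition of the phenol with loss of dimethylamine (the standard enaminone chromone synthesis) closes ring C; no stereocentre is formed.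

Step 2
Reactants: 3 5,6,7-trimethoxy-4H-chromen-4-one; 4 3-iodo-4,5-dimethoxybenzaldehyde
Product: 6 3,4-dimethoxy-5-(5,6,7-trimethoxy-4-oxo-4H-chromen-2-yl)benzaldehyde, via chromon-2-ylzinc chloride 5 (not isolated)
Conditions: 3 (1.2 equiv), TMPZnCl·LiCl (1.3 equiv), THF, 25 °C, 1 h; then 4 (1.0 equiv), Pd(dba)2 (3 mol %), P(2-furyl)3 (6 mol %), THF, 50 °C, 6 h
Reagents that add atoms: none
Why: Deprotonative zincation followed by Negishi cross-coupling: the hindered, magnesium-free zinc amide removes the most acidic proton of 3 (C2–H, on the oxygen-bearing β-carbon of the vinylogous ester) to give a β-zincated enone that is a homoenolate-type d3 nucleophile at the normally electrophilic C2, is too covalent to ring-open or to add to the free aldehyde of 4, and transmetalates to the ArPdI formed from 4 so that reductive elimination joins two natively electrophilic carbons; no stereocentre is formed.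

Step 3
Reactants: 6 3,4-dimethoxy-5-(5,6,7-trimethoxy-4-oxo-4H-chromen-2-yl)benzaldehyde
Product: 8 2-(5-hydroxy-2,3-dimethoxyphenyl)-5,6,7-trimethoxy-4H-chromen-4-one, via aryl formate 7 (not isolated)
Conditions: mCPBA (1.5 equiv), CH2Cl2, 0 → 40 °C, 6 h; aq. Na2SO3/NaHCO3 wash; then K2CO3 (0.3 equiv), MeOH, 25 °C, 30 min
Reagents that add atoms: meta-chloroperoxybenzoic acid (mCPBA), O=C(OO)c1cccc(Cl)c1
Why: Baeyer–Villiger (Dakin-type) oxidation: in the Criegee adduct the aryl group, activated by the methoxy group para to the aldehyde, migrates in preference to hydride to give formate 7, which catalytic carbonate in methanol transesterifies to the phenol, while the electron-poor pyranone double bond is inert to the peracid.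

Step 4
Reactants: 8 2-(5-hydroxy-2,3-dimethoxyphenyl)-5,6,7-trimethoxy-4H-chromen-4-one
Product: 10 5-hydroxy-2-(5-hydroxy-2,3-dimethoxyphenyl)-6,7-dimethoxy-4H-chromen-4-one, via boron chelate 9 (not isolated)
Conditions: BCl3 (1 M in CH2Cl2, 3 equiv), CH2Cl2, −78 → 0 °C, 2 h; then MeOH, aq. HCl, 25 °C
Reagents that add atoms: none
Why: Chelation-controlled Lewis-acid ether cleavage: BCl3 binds the C4 carbonyl and the peri 5-methoxy oxygen in a six-membered chelate so that chloride removes only that methyl group (the 5′-OH is merely held as an aryloxydichloroborane), and aqueous work-up hydrolyses both B–O bonds of 9 to release 10; no stereocentre is present.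

**Compound list**

1 | 1-(2-hydroxy-4,5,6-trimethoxyphenyl)ethan-1-one (2′-hydroxy-4′,5′,6′-trimethoxyacetophenone) | CC(=O)c1c(O)cc(OC)c(OC)c1OC | starting material
2 | (E)-3-(dimethylamino)-1-(2-hydroxy-4,5,6-trimethoxyphenyl)prop-2-en-1-one (not isolated) | CN(C)/C=C/C(=O)c1c(O)cc(OC)c(OC)c1OC | intermediate
3 | 5,6,7-trimethoxy-4H-chromen-4-one | COc1cc2occc(=O)c2c(OC)c1OC | intermediate
4 | 3-iodo-4,5-dimethoxybenzaldehyde (5-iodoveratraldehyde) | COc1cc(C=O)cc(I)c1OC | starting material
5 | chloro(5,6,7-trimethoxy-4-oxo-4H-chromen-2-yl)zinc, present as its LiCl complex in THF (not isolated) | COc1cc2oc([Zn]Cl)cc(=O)c2c(OC)c1OC | intermediate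
6 | 3,4-dimethoxy-5-(5,6,7-trimethoxy-4-oxo-4H-chromen-2-yl)benzaldehyde | COc1cc(C=O)cc(-c2cc(=O)c3c(OC)c(OC)c(OC)cc3o2)c1OC | intermediate
7 | 3,4-dimethoxy-5-(5,6,7-trimethoxy-4-oxo-4H-chromen-2-yl)phenyl formate (not isolated) | COc1cc(OC=O)cc(-c2cc(=O)c3c(OC)c(OC)c(OC)cc3o2)c1OC | intermediate
8 | 2-(5-hydroxy-2,3-dimethoxyphenyl)-5,6,7-trimethoxy-4H-chromen-4-one | COc1cc(O)cc(-c2cc(=O)c3c(OC)c(OC)c(OC)cc3o2)c1OC | intermediate
9 | 5-[(dichloroboranyl)oxy]-2-{5-[(dichloroboranyl)oxy]-2,3-dimethoxyphenyl}-6,7-dimethoxy-4H-chromen-4-one, the 5-O–B unit chelated to the C4 carbonyl (not isolated) | COc1cc(OB(Cl)Cl)cc(-c2cc(=O)c3c(OB(Cl)Cl)c(OC)c(OC)cc3o2)c1OC | intermediate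
10 | 5-hydroxy-2-(5-hydroxy-2,3-dimethoxyphenyl)-6,7-dimethoxy-4H-chromen-4-one (CNP0303773.0, achiral) | COc1cc(O)cc(-c2cc(=O)c3c(O)c(OC)c(OC)cc3o2)c1OC | target

**Step count and risks**

Total step count: 4. Longest linear sequence: 4 steps (1 → 3 → 6 → 8 → 10); 4 enters at step 2.

The three steps most likely to fail, in order of risk:

Step 2 (zincation/Negishi coupling). The risks are incomplete zincation of the electron-rich chromone, metalation at C3 or C8 instead of C2, and loss of the unprotected aldehyde of 4 to the metal amide. The fallback makes the same C2 carbanion kinetically and stores it as an isolable stannane, so that 4 never meets a metal amide. It sets out from 3: 3 is added to lithium 2,2,6,6-tetramethylpiperidide (1.1 equiv) in THF at −90 °C, and the short-lived 2-lithio-5,6,7-trimethoxy-4H-chromen-4-one F1 is quenched within minutes with Bu3SnCl to give 5,6,7-trimethoxy-2-(tributylstannyl)-4H-chromen-4-one F2. After chromatography, Stille coupling of F2 with 4 (Pd(PPh3)4 5 mol %, CuI 10 mol %, DMF, 60 °C) comes back to the route at 6.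

Step 3 (Baeyer–Villiger on the flavone aldehyde). The methoxy group para to the aldehyde is twisted by its two ortho neighbours and the chromonyl group is electron-withdrawing, so hydride migration to the benzoic acid may compete, and the peracid may attack the large, electron-rich substrate elsewhere. The fallback does the oxidation on the small building block before the coupling. It sets out from 4: mCPBA in CH2Cl2 gives 3-iodo-4,5-dimethoxyphenyl formate F3, which K2CO3/MeOH cleaves to 3-iodo-4,5-dimethoxyphenol F4. TBSCl/imidazole in DMF then gives tert-butyl(3-iodo-4,5-dimethoxyphenoxy)dimethylsilane F5. Negishi coupling of F5 with chromonylzinc 5 (made from 3 exactly as in step 2) gives 2-[5-(tert-butyldimethylsilyloxy)-2,3-dimethoxyphenyl]-5,6,7-trimethoxy-4H-chromen-4-one F6, and Bu4NF in THF at 0 °C comes back to the route at 8.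

Step 4 (selective 5-O-demethylation). The free 5′-phenol consumes BCl3 and makes the stoichiometry at the chelating site ill-defined. Either 8 survives or the 6-OMe next to the new boron chelate is also cleaved, and the polar diphenols are hard to separate. The fallback moves the demethylation in front of the oxidation. It sets out from 6, which has no free phenol: BCl3 (2 equiv, CH2Cl2, −78 → 0 °C) gives 3-{5-[(dichloroboranyl)oxy]-6,7-dimethoxy-4-oxo-4H-chromen-2-yl}-4,5-dimethoxybenzaldehyde F7. Work-up hydrolyses it to 3-(5-hydroxy-6,7-dimethoxy-4-oxo-4H-chromen-2-yl)-4,5-dimethoxybenzaldehyde F8, a single, non-polar, hydrogen-bonded phenol that is easy to purify. mCPBA in CH2Cl2 then gives 3-(5-hydroxy-6,7-dimethoxy-4-oxo-4H-chromen-2-yl)-4,5-dimethoxyphenyl formate F9, and K2CO3 (cat.)/MeOH comes back to the route at 10.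

**Further compounds**

F1 | step 2 | 2-lithio-5,6,7-trimethoxy-4H-chromen-4-one | [Li]c1cc(=O)c2c(OC)c(OC)c(OC)cc2o1
F2 | step 2 | 5,6,7-trimethoxy-2-(tributylstannyl)-4H-chromen-4-one | CCCC[Sn](CCCC)(CCCC)c1cc(=O)c2c(OC)c(OC)c(OC)cc2o1
F3 | step 3 | 3-iodo-4,5-dimethoxyphenyl formate | COc1cc(OC=O)cc(I)c1OC
F4 | step 3 | 3-iodo-4,5-dimethoxyphenol | COc1cc(O)cc(I)c1OC
F5 | step 3 | tert-butyl(3-iodo-4,5-dimethoxyphenoxy)dimethylsilane | COc1cc(O[Si](C)(C)C(C)(C)C)cc(I)c1OC
F6 | step 3 | 2-[5-(tert-butyldimethylsilyloxy)-2,3-dimethoxyphenyl]-5,6,7-trimethoxy-4H-chromen-4-one | COc1cc(O[Si](C)(C)C(C)(C)C)cc(-c2cc(=O)c3c(OC)c(OC)c(OC)cc3o2)c1OC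
F7 | step 4 | 3-{5-[(dichloroboranyl)oxy]-6,7-dimethoxy-4-oxo-4H-chromen-2-yl}-4,5-dimethoxybenzaldehyde | COc1cc(C=O)cc(-c2cc(=O)c3c(OB(Cl)Cl)c(OC)c(OC)cc3o2)c1OC
F8 | step 4 | 3-(5-hydroxy-6,7-dimethoxy-4-oxo-4H-chromen-2-yl)-4,5-dimethoxybenzaldehyde | COc1cc(C=O)cc(-c2cc(=O)c3c(O)c(OC)c(OC)cc3o2)c1OC
F9 | step 4 | 3-(5-hydroxy-6,7-dimethoxy-4-oxo-4H-chromen-2-yl)-4,5-dimethoxyphenyl formate | COc1cc(OC=O)cc(-c2cc(=O)c3c(O)c(OC)c(OC)cc3o2)c1OC
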